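**Retrosynthetic overview**

1. The C5 quaternary centre comes from a suprafacial Cope shift of the allyl group (C3a to C5) in a (2R,3R,3aR)-3a-allyl-cyclohexa-2,5-dienone; no ring is formed in this step.
2. That dienone comes from its 2,3-cis epimer by acid epimerisation of the benzylic ether carbon C2.
3. The dihydrofuran ring is the only ring formed in the route (C3–C3a first, then O1–C2). It arises from a cationic formal [3+2] union of the phenoxonium ion of 2-allyl-4,5-dimethoxyphenol with (Z)-methylisoeugenol under a chiral counter-anion, as in the proposed biogenesis (oxidised allylphenol plus propenylbenzene).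
4. The six-membered ring is the arene of 3,4-dimethoxyphenol (O-allylation/Claisen, then oxidative ketalisation); the Z-alkene comes from veratraldehyde by Wittig olefination.

Stereochemical reading of the target: (2R,3R,5S), with 2-aryl and 3-methyl trans and the 5-allyl group on the same face as the 2-aryl group.

Assumption: the facial sense of the chiral acid cannot be predicted with confidence; its two enantiomers are equally available, and the one that furnishes the (3R,3aR) series is used.

**Route**

Step 1
Reactants: 1 3,4-dimethoxyphenol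
Product: 3 2-allyl-4,5-dimethoxyphenol, via allyl 3,4-dimethoxyphenyl ether 2 (not isolated)
Conditions: allyl bromide, K2CO3, acetone, reflux; filter, evaporate; then neat, 190 °C, N2
Reagents that add atoms: allyl bromide C=CCBr
Why: Williamson etherification followed by aromatic Claisen rearrangement, a [3,3] shift that goes to the unhindered ortho carbon and not to the one flanked by a methoxy group; no stereocentre is formed.

Step 2
Reactants: 3 2-allyl-4,5-dimethoxyphenol
Product: 4 2-allyl-4,4,5-trimethoxycyclohexa-2,5-dien-1-one
Conditions: PhI(OAc)2, MeOH, 0 °C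
Reagents that add atoms: methanol CO
Why: Oxidative dearomatisation of a para-methoxyphenol in methanol (para-quinone monoketal formation), in which the electron-rich ring is oxidised far faster than the isolated allyl alkene; no stereocentre is formed.

Step 3
Reactants: 5 3,4-dimethoxybenzaldehyde
Product: 6 (Z)-1,2-dimethoxy-4-(prop-1-en-1-yl)benzene
Conditions: EtPPh3Br, KN(SiMe3)2, THF, −78 °C to 0 °C; chromatography on AgNO3-impregnated silica
Reagents that add atoms: ethyltriphenylphosphonium bromide CC[P+](c1ccccc1)(c1ccccc1)c1ccccc1.[Br-]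
Why: Wittig olefination with a non-stabilised ylide under lithium-free conditions, where the kinetically favoured cis-oxaphosphetane gives the Z alkene (about 9:1 expected) and argentation chromatography removes the E isomer.

Step 4
Reactants: 4 2-allyl-4,4,5-trimethoxycyclohexa-2,5-dien-1-one; 6 (Z)-1,2-dimethoxy-4-(prop-1-en-1-yl)benzene (1.5 equiv)
Product: 9 (2R,3R,3aR)-3a-allyl-2-(3,4-dimethoxyphenyl)-5-methoxy-3-methyl-3,3a-dihydro-1-benzofuran-6(2H)-one, via phenoxonium ion 7 (not isolated), via cis-cycloadduct 8 (not isolated)
Conditions: [3,3'-(2,4,6-iPr3C6H2)2-1,1'-binaphthyl-2,2'-diyl]P(O)NHSO2CF3 (10 mol%, the enantiomer that gives the 3R,3aR configuration), CH2Cl2, −60 °C; then H2O (3 equiv), TsOH·H2O (20 mol%), 23 °C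
Reagents that add atoms: water O
Why: Proposed new method: the chiral N-triflyl phosphoramide ionises ketal 4 to phenoxonium ion 7, held as a contact ion pair with its bulky chiral anion, so that the methyl-bearing carbon of the Z-alkene attacks one face of the allyl-bearing carbon with the aryl group endo (this makes methyl and allyl trans and sets C3 and C3a), the resulting veratryl cation is captured by the ring carbonyl oxygen to give 8 after hydrolysis of the O-methyl oxocarbenium to the C6 ketone, and TsOH then epimerises C2 through the reversibly formed benzylic cation to the all-trans thermodynamic isomer 9; the closest known reaction types are the racemic strong-acid quinone monoketal/propenylbenzene formal [3+2] cycloaddition and asymmetric counteranion-directed additions of alkenes to oxocarbenium ions.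

Step 5
Reactants: 9 (2R,3R,3aR)-3a-allyl-2-(3,4-dimethoxyphenyl)-5-methoxy-3-methyl-3,3a-dihydro-1-benzofuran-6(2H)-one
Product: 10 (2R,3R,5S)-5-allyl-2-(3,4-dimethoxyphenyl)-5-methoxy-3-methyl-2,3-dihydro-1-benzofuran-6(5H)-one
Conditions: PhMe, 110 °C, sealed tube, followed by HPLC and stopped at about 80% conversion; 9 recycled
Reagents that add atoms: none
Why: Cope rearrangement, a concerted suprafacial [3,3]-sigmatropic shift of the allyl group from C3a to the methoxy-bearing C5 across the same ring face, which transfers the 3aR configuration into 5S (allyl cis to aryl) and leaves C2 and C3 untouched; relief of congestion at the quaternary C3a next to C3 should favour it.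

**Compound list**

1 | 3,4-dimethoxyphenol | COc1ccc(O)cc1OC | starting material
2 | allyl 3,4-dimethoxyphenyl ether (4-(allyloxy)-1,2-dimethoxybenzene) | C=CCOc1ccc(OC)c(OC)c1 | intermediate
3 | 2-allyl-4,5-dimethoxyphenol | C=CCc1cc(OC)c(OC)cc1O | intermediate
4 | 2-allyl-4,4,5-trimethoxycyclohexa-2,5-dien-1-one | C=CCC1=CC(OC)(OC)C(OC)=CC1=O | intermediate
5 | 3,4-dimethoxybenzaldehyde (veratraldehyde) | COc1ccc(C=O)cc1OC | starting material
6 | (Z)-1,2-dimethoxy-4-(prop-1-en-1-yl)benzene | C/C=C\c1ccc(OC)c(OC)c1 | intermediate
7 | (5-allyl-2-methoxy-4-oxocyclohexa-2,5-dien-1-ylidene)(methyl)oxonium (2-allyl-4,5-dimethoxyphenoxonium ion, paired with the chiral phosphoramide anion) | C=CCC1=CC(=[O+]C)C(OC)=CC1=O | intermediate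
8 | (2S,3R,3aR)-3a-allyl-2-(3,4-dimethoxyphenyl)-5-methoxy-3-methyl-3,3a-dihydro-1-benzofuran-6(2H)-one (2,3-cis; allyl trans to methyl and aryl) | C=CC[C@@]12C=C(OC)C(=O)C=C1O[C@H](c1ccc(OC)c(OC)c1)[C@@H]2C | intermediate
9 | (2R,3R,3aR)-3a-allyl-2-(3,4-dimethoxyphenyl)-5-methoxy-3-methyl-3,3a-dihydro-1-benzofuran-6(2H)-one (2,3-trans; allyl cis to aryl) | C=CC[C@@]12C=C(OC)C(=O)C=C1O[C@@H](c1ccc(OC)c(OC)c1)[C@@H]2C | intermediate
10 | (2R,3R,5S)-5-allyl-2-(3,4-dimethoxyphenyl)-5-methoxy-3-methyl-2,3-dihydro-1-benzofuran-6(5H)-one | C=CC[C@]1(OC)C=C2C(=CC1=O)O[C@@H](c1ccc(OC)c(OC)c1)[C@@H]2C | target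

**Step count and risks**

Total steps: 5. Longest linear sequence: 4 steps (steps 1, 2, 4 and 5; step 3 is the convergent branch).

Steps most likely to fail:

Step 4. The enantioselectivity of the ion-pair-controlled cycloaddition is untested. Bicyclo[3.2.1]octane adducts, acid dimerisation or Z-to-E isomerisation of 6 can compete, and the benzylic cation of the TsOH stage could fragment back and erode ee. The fallback replaces asymmetric catalysis by resolution. It sets out from 4 and 6: catalytic 2,4,6-trinitrobenzenesulfonic acid in MeCN at −30 °C gives 8 together with its mirror image, (2R,3S,3aS)-3a-allyl-2-(3,4-dimethoxyphenyl)-5-methoxy-3-methyl-3,3a-dihydro-1-benzofuran-6(2H)-one F1. The same TsOH epimerisation then gives 9 together with (2S,3S,3aS)-3a-allyl-2-(3,4-dimethoxyphenyl)-5-methoxy-3-methyl-3,3a-dihydro-1-benzofuran-6(2H)-one F2. Preparative chromatography on an amylose tris(3,5-dimethylphenylcarbamate) phase separates the two, and the route is rejoined at 9.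

Step 5. The ortho-dienone product can go on by retro-Claisen cleavage to the aromatic allyl ether. The allyl group can also migrate to C7 and aromatise, and traces of acid left in 9 promote such shifts. The fallback reverses the order of the last two events. It sets out from 8, isolated by leaving out the TsOH stage of step 4 so that it has not seen strong acid at room temperature. Thermolysis in toluene gives (2S,3R,5S)-5-allyl-2-(3,4-dimethoxyphenyl)-5-methoxy-3-methyl-2,3-dihydro-1-benzofuran-6(5H)-one F3. Catalytic TsOH in CH2Cl2 at 23 °C then epimerises C2 to the trans isomer, which is 10.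

Step 3. The Z:E ratio may be too low or the E isomer may not be fully removed; it would lead into the wrong 3,3a-cis diastereomer series. The fallback builds the Z geometry through a stereodefined vinyl iodide. It sets out from 5: (iodomethyl)triphenylphosphonium iodide and NaN(SiMe3)2 in THF at −78 °C give (Z)-4-(2-iodoethenyl)-1,2-dimethoxybenzene F4 with high Z selectivity. MeZnCl with Pd(PPh3)4 in THF then replaces iodine by methyl with retention, and the route is rejoined at 6.

**Further compounds**

F1 | step 4 | (2R,3S,3aS)-3a-allyl-2-(3,4-dimethoxyphenyl)-5-methoxy-3-methyl-3,3a-dihydro-1-benzofuran-6(2H)-one | C=CC[C@]12C=C(OC)C(=O)C=C1O[C@@H](c1ccc(OC)c(OC)c1)[C@H]2C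
F2 | step 4 | (2S,3S,3aS)-3a-allyl-2-(3,4-dimethoxyphenyl)-5-methoxy-3-methyl-3,3a-dihydro-1-benzofuran-6(2H)-one | C=CC[C@]12C=C(OC)C(=O)C=C1O[C@H](c1ccc(OC)c(OC)c1)[C@H]2C
F3 | step 5 | (2S,3R,5S)-5-allyl-2-(3,4-dimethoxyphenyl)-5-methoxy-3-methyl-2,3-dihydro-1-benzofuran-6(5H)-one | C=CC[C@]1(OC)C=C2C(=CC1=O)O[C@H](c1ccc(OC)c(OC)c1)[C@@H]2C
F4 | step 3 | (Z)-4-(2-iodoethenyl)-1,2-dimethoxybenzene | I/C=C\c1ccc(OC)c(OC)c1
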